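**Retrosynthetic overview**

1. The target is meso: ring A (C1 R, C2 S) and ring B (C1 S, C2 R) are constitutionally identical cyclohexanes (C1 = quaternary carbon with methyl and 4-methylpent-3-enoyl, C2 = carbinol, C3 = ring carbon of the exocyclic Z-alkene), joined C3 to C3 by =CH–CH2–CH2–CH=.
2. Enabling feature: in each ring the C2 hydroxyl is β to the side-chain ketone on C1 (aldol retron across C1–C2) and C2 is the carbonyl carbon of a (Z)-2-alkylidene aldehyde on C3. Each ring is therefore the intramolecular aldol of a C1 enolate, released regiospecifically from an allyl β-keto ester by palladium, and the mirror-image rings come from mirror-image ligands.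
3. Disconnections: ring A C1–C2 (key step, last); ring B C1–C2 (same reaction, enantiomeric ligand); both C6–C1 bonds (alkylation of one allyl β-keto ester 8, used twice); both exocyclic C=C bonds (Z-selective Wittig reactions of α-silyloxy ketones with a C4 bis-phosphonium salt).
4. Order of ring formation: ring B (step 11), then ring A (step 16). The racemic quaternary ester centres are erased on decarboxylation; all four stereocentres come from the two cyclisations.

Key step: step 16

The t-Bu-PHOX enantiomers in steps 11 and 16 are the ones that give the (1S,2R) ring and the (1R,2S) ring, respectively; a first run of step 11 will show the sense of induction and so fix the choice for both.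

**Route**

Step 1
Reactants: 1 2,2,5-trimethyl-1,3-dioxane-4,6-dione; 2 prop-2-en-1-ol
Product: 3 2-methyl-3-oxo-3-(prop-2-en-1-yloxy)propanoic acid
Conditions: neat 2 (excess), 100 °C
Reagents that add atoms: none
Why: Alcoholysis of the Meldrum's acid ring opens it to the malonic half ester with loss of acetone; the product is racemic and its stereocentre is erased later.

Step 2
Reactants: 4 4-methylpent-3-enoic acid; 5 1,1'-carbonyldiimidazole; 3 2-methyl-3-oxo-3-(prop-2-en-1-yloxy)propanoic acid
Product: 8 prop-2-en-1-yl 2,6-dimethyl-3-oxohept-5-enoate, via acyl imidazole 6 (not isolated), via acylmalonic acid 7 (not isolated)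
Conditions: 4, 5, THF, rt; then 3, MgCl2, Et3N, MeCN, rt; aqueous citric acid work-up
Reagents that add atoms: none
Why: Masamune–Claisen condensation, in which the magnesium enolate of the half ester is C-acylated by the acyl imidazole and the acylmalonic acid loses CO2 on acidification, is neutral enough to keep the skipped (β,γ) double bond out of conjugation.

Step 3
Reactants: 9 4-chlorobutanoyl chloride; 10 1,1,2-tris(trimethylsilyloxy)ethene
Product: 13 5-chloro-1-hydroxypentan-2-one, via silyl ester 11 (not isolated), via hydroxy keto acid 12 (not isolated)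
Conditions: neat, 95 °C; then 0.6 M HCl, dioxane, 85 °C
Reagents that add atoms: none
Why: C-acylation of the electron-rich tris(silyloxy)ethene by the acid chloride, then hydrolysis and decarboxylation of the α-hydroxy-β-keto acid, is the standard homologation of an acid chloride to a hydroxymethyl ketone.

Step 4
Reactants: 13 5-chloro-1-hydroxypentan-2-one
Product: 14 5-chloro-1-[(triethylsilyl)oxy]pentan-2-one
Conditions: Et3SiCl, imidazole, CH2Cl2, 0 °C
Reagents that add atoms: chlorotriethylsilane, CC[Si](Cl)(CC)CC
Why: Silylation of the primary alcohol with a silyl group that can later be removed in the presence of a tert-butyldimethylsilyl ether.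

Step 5
Reactants: 8 prop-2-en-1-yl 2,6-dimethyl-3-oxohept-5-enoate; 14 5-chloro-1-[(triethylsilyl)oxy]pentan-2-one
Product: 17 prop-2-en-1-yl 2,6-dimethyl-3-oxo-2-{4-oxo-5-[(triethylsilyl)oxy]pentyl}hept-5-enoate, via sodium enolate 15 (not isolated), via iodide 16 (not isolated)
Conditions: 8, NaH (slightly less than 8), DMF, 0 °C; then 14, NaI (cat.), 45 °C
Reagents that add atoms: none
Why: C-alkylation of the stabilised β-keto ester enolate by the primary iodide formed in the flask (Finkelstein exchange); the enolate is the only base present and is too weak to move the skipped double bond, and the new quaternary centre is racemic and erased later.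

Step 6
Reactants: 13 5-chloro-1-hydroxypentan-2-one
Product: 18 1-{[tert-butyl(dimethyl)silyl]oxy}-5-chloropentan-2-one
Conditions: t-BuMe2SiCl, imidazole, CH2Cl2, 0 °C to rt
Reagents that add atoms: tert-butyl(chloro)dimethylsilane, CC(C)(C)[Si](C)(C)Cl
Why: Silylation of the primary alcohol with the more robust of the two silyl groups, so that the two ends of the later diene can be unmasked one after the other.

Step 7
Reactants: 19 butane-1,4-diylbis(triphenylphosphonium) dibromide; 18 1-{[tert-butyl(dimethyl)silyl]oxy}-5-chloropentan-2-one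
Product: 21 [(4Z)-5-({[tert-butyl(dimethyl)silyl]oxy}methyl)-8-chlorooct-4-en-1-yl](triphenyl)phosphonium bromide, via mono-ylide 20 (not isolated)
Conditions: 19 (3 equiv), KN(SiMe3)2 (1 equiv), THF, 0 °C; then 18, −78 °C to rt
Reagents that add atoms: none
Why: Wittig olefination of an α-silyloxy ketone with an unstabilised ylide is known to place the new chain cis to the CH2OSi group (Z-trisubstituted allylic ether), and the excess of bis-salt with one equivalent of base should engage only one phosphonium end.

Step 8
Reactants: 21 [(4Z)-5-({[tert-butyl(dimethyl)silyl]oxy}methyl)-8-chlorooct-4-en-1-yl](triphenyl)phosphonium bromide; 17 prop-2-en-1-yl 2,6-dimethyl-3-oxo-2-{4-oxo-5-[(triethylsilyl)oxy]pentyl}hept-5-enoate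
Product: 23 prop-2-en-1-yl 2-[(4Z,8Z)-9-({[tert-butyl(dimethyl)silyl]oxy}methyl)-12-chloro-4-{[(triethylsilyl)oxy]methyl}dodeca-4,8-dien-1-yl]-2,6-dimethyl-3-oxohept-5-enoate, via ylide 22 (not isolated)
Conditions: KN(SiMe3)2, THF, −78 °C; then 17, −78 to 0 °C
Reagents that add atoms: none
Why: Second Z-selective Wittig olefination of an α-silyloxy ketone; the α-silyloxy ketone carbonyl is far more electrophilic than the hindered ketone next to the quaternary carbon or the ester, so the ylide should add there first.

Step 9
Reactants: 23 (the diene of step 8)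
Product: 24 prop-2-en-1-yl 2-[(4Z,8Z)-9-({[tert-butyl(dimethyl)silyl]oxy}methyl)-12-chloro-4-(hydroxymethyl)dodeca-4,8-dien-1-yl]-2,6-dimethyl-3-oxohept-5-enoate
Conditions: pyridinium p-toluenesulfonate (cat.), MeOH/CH2Cl2, 0 °C
Reagents that add atoms: none
Why: Acid-catalysed methanolysis cleaves a primary triethylsilyl ether much faster than a primary tert-butyldimethylsilyl ether, which frees only the allylic alcohol of the ring B end.

Step 10
Reactants: 24 (the allylic alcohol of step 9)
Product: 25 prop-2-en-1-yl 2-[(4Z,8Z)-9-({[tert-butyl(dimethyl)silyl]oxy}methyl)-12-chloro-4-formyldodeca-4,8-dien-1-yl]-2,6-dimethyl-3-oxohept-5-enoate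
Conditions: TEMPO (cat.), PhI(OAc)2, CH2Cl2, rt
Reagents that add atoms: none
Why: The oxoammonium oxidation of primary allylic alcohols gives (Z)-enals without Z-to-E isomerisation (as in nerol to neral) and leaves the keto ester and the alkenes alone.

Step 11
Reactants: 25 (the Z-enal of step 10)
Product: 27 1-[(1S,2R,3Z)-3-[(4Z)-5-({[tert-butyl(dimethyl)silyl]oxy}methyl)-8-chlorooct-4-en-1-ylidene]-2-hydroxy-1-methylcyclohexyl]-4-methylpent-3-en-1-one, via palladium enolate 26 (not isolated)
Conditions: Pd2(dba)3 (2.5 mol %), t-Bu-PHOX (6 mol %, enantiomer matched to the required 1S,2R configuration of ring B), diethyl methylmalonate (1.1 equiv), toluene, 25 °C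
Reagents that add atoms: none
Why: Proposed new method: the palladium-catalysed decarboxylative aldol cyclisation of allyl 2-methyl-2-(ω-formylalkyl)-3-oxoalkanoates is known with achiral phosphines, and the new element is ligand control of the enolate face; here the enolate 26, with the ligand of the appropriate hand, closes ring B by a 6-(enolexo)-exo-trig aldol that should set C1 as S and, through the chair transition state described in step 16, the hydroxyl cis to the acyl group (C2 R), while the alkyl chloride and silyl ether of the other end are inert to zerovalent palladium.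

Step 12
Reactants: 27 (the ring B aldol of step 11)
Product: 28 1-[(1S,2R,3Z)-3-[(4Z)-5-({[tert-butyl(dimethyl)silyl]oxy}methyl)-8-chlorooct-4-en-1-ylidene]-1-methyl-2-[(triethylsilyl)oxy]cyclohexyl]-4-methylpent-3-en-1-one
Conditions: Et3SiOTf, 2,6-lutidine, CH2Cl2, −78 °C
Reagents that add atoms: triethylsilyl trifluoromethanesulfonate, CC[Si](CC)(CC)OS(=O)(=O)C(F)(F)F
Why: Silylation of the hindered aldol hydroxyl blocks retro-aldol opening (and with it loss of the ring B stereocentres) during the basic alkylation that follows.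

Step 13
Reactants: 28 (the ring B silyl ether of step 12); 8 prop-2-en-1-yl 2,6-dimethyl-3-oxohept-5-enoate
Product: 31 prop-2-en-1-yl 2-[(4Z,8Z)-4-({[tert-butyl(dimethyl)silyl]oxy}methyl)-8-{(2R,3S)-3-methyl-3-(4-methylpent-3-enoyl)-2-[(triethylsilyl)oxy]cyclohexylidene}oct-4-en-1-yl]-2,6-dimethyl-3-oxohept-5-enoate, via potassium enolate 29 (not isolated), via iodide 30 (not isolated)
Conditions: 8, KN(SiMe3)2 (0.95 equiv relative to 8, titrated solution), THF, −78 to 0 °C; then DMF, 28, KI (cat.), 45 °C
Reagents that add atoms: none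
Why: C-alkylation of a stabilised β-keto ester enolate by a primary iodide formed in the flask (Finkelstein exchange), here with the more dissociated potassium enolate, which suits the larger and more valuable electrophile, and with a titrated soluble amide base dosed just short of 8 so that the enolate is the only base left when 28 is added; it should not touch the protected aldol or the skipped enones, and the new quaternary ester centre (a mixture of two epimers) is erased in step 16.

Step 14
Reactants: 31 (the keto ester of step 13)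
Product: 32 prop-2-en-1-yl 2-[(4Z,8Z)-4-(hydroxymethyl)-8-[(2R,3S)-2-hydroxy-3-methyl-3-(4-methylpent-3-enoyl)cyclohexylidene]oct-4-en-1-yl]-2,6-dimethyl-3-oxohept-5-enoate
Conditions: HF·pyridine, pyridine, THF, 0 °C to rt
Reagents that add atoms: none
Why: Buffered hydrogen fluoride removes both silyl ethers without the basic conditions that could trigger retro-aldol opening of ring B or conjugation of the skipped enones.

Step 15
Reactants: 32 (the diol of step 14)
Product: 33 prop-2-en-1-yl 2-[(4Z,8Z)-4-formyl-8-[(2R,3S)-2-hydroxy-3-methyl-3-(4-methylpent-3-enoyl)cyclohexylidene]oct-4-en-1-yl]-2,6-dimethyl-3-oxohept-5-enoate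
Conditions: TEMPO (cat.), PhI(OAc)2, CH2Cl2, rt
Reagents that add atoms: none
Why: The oxoammonium oxidation takes the primary allylic alcohol far faster than the hindered secondary alcohol of ring B and keeps the Z geometry of the new enal.

Step 16
Reactants: 33 (the Z-enal of step 15)
Product: 35 1-[(1R,2S,3Z)-2-hydroxy-3-{(4Z)-4-[(2R,3S)-2-hydroxy-3-methyl-3-(4-methylpent-3-enoyl)cyclohexylidene]butylidene}-1-methylcyclohexyl]-4-methylpent-3-en-1-one, via palladium enolate 34 (not isolated)
Conditions: Pd2(dba)3 (2.5 mol %), t-Bu-PHOX (6 mol %, enantiomer matched to the required 1R,2S configuration of ring A), diethyl methylmalonate (1.1 equiv), toluene, 25 °C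
Reagents that add atoms: none
Why: Proposed new method: zerovalent palladium bearing t-Bu-PHOX adds oxidatively to the allyl ester of 33 and the carboxylate loses CO2, which unmasks the fully substituted C1 enolate 34 regiospecifically (never on the side of the skipped alkene) as a chiral palladium enolate whose E and Z forms interconvert; its carbon adds to the (Z)-enal carbonyl in a 6-(enolexo)-exo-trig aldol closure of ring A, after which diethyl methylmalonate protonates the alkoxide and carries the allyl group away, returning zerovalent palladium. The closest known reactions are the palladium-catalysed decarboxylative aldol cyclisation of allyl 2-methyl-2-(ω-formylalkyl)-3-oxoalkanoates to 2-acyl-2-methylcycloalkanols with achiral phosphines, and the enantioconvergent capture of acyclic, fully substituted palladium–PHOX enolates in decarboxylative asymmetric allylic alkylation; the new element is ligand-controlled face selection in the aldol event. The quaternary C1 is set by the ligand, which should shield one enolate face (C1 R with the chosen enantiomer). C2 follows from the closed chair transition state, in which the aldehyde oxygen must be axial to escape A(1,3) strain with the linker chain cis to it on the exocyclic alkene and the acyl group equatorial to stay bridged through the metal to that oxygen, so the hydroxyl ends cis to the acyl group (C2 S); the Z-alkene is already in place and is not touched. The step needs 1,2-addition (6-exo) over 1,4-addition (6-endo), aldol over C-allylation of the enolate, and catalyst control independent of ring B; the first two rest on the oxygen-bridged six-membered transition state and the short tether, the third on the eight atoms between ring B and the reacting end. The malonate also buffers the medium so that ring B does not open by retro-aldol, and the product of this step is the target itself.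

**Compound list**

1 | 2,2,5-trimethyl-1,3-dioxane-4,6-dione | CC1C(=O)OC(C)(C)OC1=O | starting material
2 | prop-2-en-1-ol | C=CCO | starting material
3 | 2-methyl-3-oxo-3-(prop-2-en-1-yloxy)propanoic acid (racemic) | C=CCOC(=O)C(C)C(=O)O | intermediate
4 | 4-methylpent-3-enoic acid | CC(C)=CCC(=O)O | starting material
5 | 1,1'-carbonyldiimidazole | O=C(n1ccnc1)n1ccnc1 | starting material
6 | 1-(1H-imidazol-1-yl)-4-methylpent-3-en-1-one | CC(C)=CCC(=O)n1ccnc1 | intermediate
7 | 2,6-dimethyl-3-oxo-2-[(prop-2-en-1-yloxy)carbonyl]hept-5-enoic acid (racemic, present as its magnesium salt) | CC(C)=CCC(=O)C(C)(C(=O)O)C(=O)OCC=C | intermediate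
8 | prop-2-en-1-yl 2,6-dimethyl-3-oxohept-5-enoate (racemic) | C=CCOC(=O)C(C)C(=O)CC=C(C)C | intermediate
9 | 4-chlorobutanoyl chloride | O=C(Cl)CCCCl | starting material
10 | 1,1,2-tris(trimethylsilyloxy)ethene | C[Si](C)(C)OC=C(O[Si](C)(C)C)O[Si](C)(C)C | starting material
11 | trimethylsilyl 6-chloro-3-oxo-2-(trimethylsilyloxy)hexanoate | C[Si](C)(C)OC(C(=O)CCCCl)C(=O)O[Si](C)(C)C | intermediate
12 | 6-chloro-2-hydroxy-3-oxohexanoic acid | OC(C(=O)CCCCl)C(=O)O | intermediate
13 | 5-chloro-1-hydroxypentan-2-one | OCC(=O)CCCCl | intermediate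
14 | 5-chloro-1-[(triethylsilyl)oxy]pentan-2-one | CC[Si](CC)(CC)OCC(=O)CCCCl | intermediate
15 | sodium enolate of 8 | [Na+].C=CCOC(=O)C(C)=C([O-])CC=C(C)C | intermediate
16 | 5-iodo-1-[(triethylsilyl)oxy]pentan-2-one | CC[Si](CC)(CC)OCC(=O)CCCI | intermediate
17 | prop-2-en-1-yl 2,6-dimethyl-3-oxo-2-{4-oxo-5-[(triethylsilyl)oxy]pentyl}hept-5-enoate (racemic) | C=CCOC(=O)C(C)(CCCC(=O)CO[Si](CC)(CC)CC)C(=O)CC=C(C)C | intermediate
18 | 1-{[tert-butyl(dimethyl)silyl]oxy}-5-chloropentan-2-one | CC(C)(C)[Si](C)(C)OCC(=O)CCCCl | intermediate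
19 | butane-1,4-diylbis(triphenylphosphonium) dibromide | [Br-].[Br-].c1ccc(cc1)[P+](c1ccccc1)(c1ccccc1)CCCC[P+](c1ccccc1)(c1ccccc1)c1ccccc1 | starting material
20 | mono-ylide of 19 | [Br-].c1ccc(cc1)[P+](c1ccccc1)(c1ccccc1)CCC[CH-][P+](c1ccccc1)(c1ccccc1)c1ccccc1 | intermediate
21 | [(4Z)-5-({[tert-butyl(dimethyl)silyl]oxy}methyl)-8-chlorooct-4-en-1-yl](triphenyl)phosphonium bromide | [Br-].ClCCC/C(CO[Si](C)(C)C(C)(C)C)=C/CCC[P+](c1ccccc1)(c1ccccc1)c1ccccc1 | intermediate
22 | ylide of 21 | ClCCC/C(CO[Si](C)(C)C(C)(C)C)=C/CC[CH-][P+](c1ccccc1)(c1ccccc1)c1ccccc1 | intermediate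
23 | prop-2-en-1-yl 2-[(4Z,8Z)-9-({[tert-butyl(dimethyl)silyl]oxy}methyl)-12-chloro-4-{[(triethylsilyl)oxy]methyl}dodeca-4,8-dien-1-yl]-2,6-dimethyl-3-oxohept-5-enoate (racemic at C2) | ClCCC/C(CO[Si](C)(C)C(C)(C)C)=C/CC/C=C(CO[Si](CC)(CC)CC)/CCCC(C)(C(=O)OCC=C)C(=O)CC=C(C)C | intermediate
24 | prop-2-en-1-yl 2-[(4Z,8Z)-9-({[tert-butyl(dimethyl)silyl]oxy}methyl)-12-chloro-4-(hydroxymethyl)dodeca-4,8-dien-1-yl]-2,6-dimethyl-3-oxohept-5-enoate (racemic at C2) | ClCCC/C(CO[Si](C)(C)C(C)(C)C)=C/CC/C=C(CO)/CCCC(C)(C(=O)OCC=C)C(=O)CC=C(C)C | intermediate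
25 | prop-2-en-1-yl 2-[(4Z,8Z)-9-({[tert-butyl(dimethyl)silyl]oxy}methyl)-12-chloro-4-formyldodeca-4,8-dien-1-yl]-2,6-dimethyl-3-oxohept-5-enoate (racemic at C2) | ClCCC/C(CO[Si](C)(C)C(C)(C)C)=C/CC/C=C(C=O)/CCCC(C)(C(=O)OCC=C)C(=O)CC=C(C)C | intermediate
26 | palladium enolate from 25 after loss of CO2 (drawn as the enolate anion; counter-ion (allyl)palladium–PHOX cation; enolate geometry mobile) | ClCCC/C(CO[Si](C)(C)C(C)(C)C)=C/CC/C=C(C=O)/CCCC(C)=C([O-])CC=C(C)C | intermediate
27 | 1-[(1S,2R,3Z)-3-[(4Z)-5-({[tert-butyl(dimethyl)silyl]oxy}methyl)-8-chlorooct-4-en-1-ylidene]-2-hydroxy-1-methylcyclohexyl]-4-methylpent-3-en-1-one (ring B, hydroxyl cis to acyl) | ClCCC/C(CO[Si](C)(C)C(C)(C)C)=C/CC/C=C1/CCC[C@](C)(C(=O)CC=C(C)C)[C@@H]1O | intermediate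
28 | 1-[(1S,2R,3Z)-3-[(4Z)-5-({[tert-butyl(dimethyl)silyl]oxy}methyl)-8-chlorooct-4-en-1-ylidene]-1-methyl-2-[(triethylsilyl)oxy]cyclohexyl]-4-methylpent-3-en-1-one | ClCCC/C(CO[Si](C)(C)C(C)(C)C)=C/CC/C=C1/CCC[C@](C)(C(=O)CC=C(C)C)[C@@H]1O[Si](CC)(CC)CC | intermediate
29 | potassium enolate of 8 | [K+].C=CCOC(=O)C(C)=C([O-])CC=C(C)C | intermediate
30 | iodide corresponding to 28 (8-iodo in place of 8-chloro) | ICCC/C(CO[Si](C)(C)C(C)(C)C)=C/CC/C=C1/CCC[C@](C)(C(=O)CC=C(C)C)[C@@H]1O[Si](CC)(CC)CC | intermediate
31 | prop-2-en-1-yl 2-[(4Z,8Z)-4-({[tert-butyl(dimethyl)silyl]oxy}methyl)-8-{(2R,3S)-3-methyl-3-(4-methylpent-3-enoyl)-2-[(triethylsilyl)oxy]cyclohexylidene}oct-4-en-1-yl]-2,6-dimethyl-3-oxohept-5-enoate (both epimers at the ester-bearing carbon) | C=CCOC(=O)C(C)(CCC/C(CO[Si](C)(C)C(C)(C)C)=C/CC/C=C1/CCC[C@](C)(C(=O)CC=C(C)C)[C@@H]1O[Si](CC)(CC)CC)C(=O)CC=C(C)C | intermediate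
32 | prop-2-en-1-yl 2-[(4Z,8Z)-4-(hydroxymethyl)-8-[(2R,3S)-2-hydroxy-3-methyl-3-(4-methylpent-3-enoyl)cyclohexylidene]oct-4-en-1-yl]-2,6-dimethyl-3-oxohept-5-enoate (both epimers at the ester-bearing carbon) | C=CCOC(=O)C(C)(CCC/C(CO)=C/CC/C=C1/CCC[C@](C)(C(=O)CC=C(C)C)[C@@H]1O)C(=O)CC=C(C)C | intermediate
33 | prop-2-en-1-yl 2-[(4Z,8Z)-4-formyl-8-[(2R,3S)-2-hydroxy-3-methyl-3-(4-methylpent-3-enoyl)cyclohexylidene]oct-4-en-1-yl]-2,6-dimethyl-3-oxohept-5-enoate (both epimers at the ester-bearing carbon) | C=CCOC(=O)C(C)(CCC/C(C=O)=C/CC/C=C1/CCC[C@](C)(C(=O)CC=C(C)C)[C@@H]1O)C(=O)CC=C(C)C | intermediate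
34 | palladium enolate from 33 after loss of CO2 (drawn as the enolate anion; counter-ion (allyl)palladium–PHOX cation; enolate geometry mobile) | CC(C)=CCC([O-])=C(C)CCC/C(C=O)=C/CC/C=C1/CCC[C@](C)(C(=O)CC=C(C)C)[C@@H]1O | intermediate
35 | 1-[(1R,2S,3Z)-2-hydroxy-3-{(4Z)-4-[(2R,3S)-2-hydroxy-3-methyl-3-(4-methylpent-3-enoyl)cyclohexylidene]butylidene}-1-methylcyclohexyl]-4-methylpent-3-en-1-one (meso; both exocyclic alkenes Z, each hydroxyl cis to its acyl group) | CC(C)=CCC(=O)[C@]1(C)CCC/C(=C/CC/C=C2/CCC[C@](C)(C(=O)CC=C(C)C)[C@@H]2O)[C@@H]1O | target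

**Step count and risks**

Total steps: 16. Longest linear sequence: 12 (steps 3, 4, 5, then 8 to 16).

Steps most likely to fail:

1. Step 16 (Proposed new method). What may go wrong: the chiral palladium enolate may add to the aldehyde with poor face selectivity, or C-allylation or protonation of the enolate may outrun the aldol closure. Fallback, known chemistry, from 33 back to 35: the absolute configuration of ring A is no longer induced but selected. Ring A is closed from 33 by the known ligand-achiral decarboxylative aldol cyclisation (palladium diacetate/PPh3, reduced in the flask to zerovalent palladium, diethyl methylmalonate, MeCN, rt). Because ring B is already fixed, the two cis ring A products are diastereomers, the meso target 35 and the C2-symmetric (1S,2R,1'S,2'R) isomer F1, and they are separated by preparative HPLC to give 35.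

2. Step 11 (Proposed new method). What may go wrong: insufficient enantiofacial control at the palladium enolate, or enolate allylation competing with ring closure. Fallback, known chemistry, from 25 back to 27: the same achiral decarboxylative aldol cyclisation (palladium diacetate/PPh3, diethyl methylmalonate, MeCN, rt) gives the racemic cis aldol, that is 27 together with its enantiomer F2. Resolution by preparative HPLC on a polysaccharide-based chiral stationary phase delivers 27, which re-enters the route at step 12.

3. Step 8. What may go wrong: the basic ylide may deprotonate the keto ester partner next to its skipped alkene (conjugation of the enone, loss of ylide) instead of adding to the α-silyloxy ketone. Fallback, from 21 and 8 back to 23: the keto ester is kept away from the ylide and attached afterwards through a halide that is more reactive than the chloride of the other arm. Commercial 5-bromopent-1-ene is converted by ketohydroxylation (RuCl3 cat., 2KHSO5·KHSO4·K2SO4, NaHCO3, EtOAc/MeCN/H2O) into 5-bromo-1-hydroxypentan-2-one F3, which is silylated (Et3SiCl, imidazole) to 5-bromo-1-[(triethylsilyl)oxy]pentan-2-one F4. Ylide 22, made from 21 as in step 8, is condensed with F4 to the bromo chloro diene F5. The sodium enolate 15, generated from 8 and NaH exactly as in step 5, is then alkylated by F5 in DMF at rt without iodide, where the bromide should react and the chloride should not, to give 23.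

Further compounds
F1 | step 16 | 1-[(1S,2R,3Z)-2-hydroxy-3-{(4Z)-4-[(2R,3S)-2-hydroxy-3-methyl-3-(4-methylpent-3-enoyl)cyclohexylidene]butylidene}-1-methylcyclohexyl]-4-methylpent-3-en-1-one (C2-symmetric diastereomer of 35) | CC(C)=CCC(=O)[C@@]1(C)CCC/C(=C/CC/C=C2/CCC[C@](C)(C(=O)CC=C(C)C)[C@@H]2O)[C@H]1O
F2 | step 11 | 1-[(1R,2S,3Z)-3-[(4Z)-5-({[tert-butyl(dimethyl)silyl]oxy}methyl)-8-chlorooct-4-en-1-ylidene]-2-hydroxy-1-methylcyclohexyl]-4-methylpent-3-en-1-one (enantiomer of 27) | ClCCC/C(CO[Si](C)(C)C(C)(C)C)=C/CC/C=C1/CCC[C@@](C)(C(=O)CC=C(C)C)[C@H]1O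
F3 | step 8 | 5-bromo-1-hydroxypentan-2-one | OCC(=O)CCCBr
F4 | step 8 | 5-bromo-1-[(triethylsilyl)oxy]pentan-2-one | CC[Si](CC)(CC)OCC(=O)CCCBr
F5 | step 8 | (4Z,8Z)-1-bromo-9-({[tert-butyl(dimethyl)silyl]oxy}methyl)-12-chloro-4-{[(triethylsilyl)oxy]methyl}dodeca-4,8-diene | ClCCC/C(CO[Si](C)(C)C(C)(C)C)=C/CC/C=C(CO[Si](CC)(CC)CC)/CCCBr
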